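**Assumption:** the target has no stereocentres, so "single enantiomer" is taken to mean the single geometric isomer drawn: (2E)-geranyl ether and (E)-enone.

## Retrosynthetic overview

1. The enone is not made by Claisen–Schmidt aldol condensation. The ArC(=O)–CH= bond is formed by chelation-assisted Rh-catalysed intermolecular hydroacylation of a terminal aryl alkyne with a salicylaldehyde, where the 2-OH needed in the target is also the directing group.
2. Target 7 ⇒ TBS-protected chalcone 6 ⇒ salicylaldehyde 3 + aryl alkyne 5. This step is fully atom-economic and sets the E-enone by syn H/acyl addition.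
3. 3 ⇒ 2,4-dihydroxybenzaldehyde 1 + geranyl bromide 2 by regioselective 4-O-alkylation. 5 ⇒ 4-ethynylphenol 4 by silylation.
4. No rings are formed. Both arenes are purchased, and the geranyl (2E) geometry is purchased and never touched.

## Route

**Step 1**
Reactants: 1, 2,4-dihydroxybenzaldehyde; 2, geranyl bromide [(2E)-1-bromo-3,7-dimethylocta-2,6-diene]
Product: 3, 4-{[(2E)-3,7-dimethylocta-2,6-dien-1-yl]oxy}-2-hydroxybenzaldehyde
Conditions: 2 (1.1 equiv), CsHCO3 (1.5 equiv), MeCN, 60 °C
Reagents that add atoms: none beyond reactant 2, geranyl bromide, CC(C)=CCC/C(C)=C/CBr (C10H17 retained, Br lost)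
Why: Williamson etherification with a weak bicarbonate base ionises only the more acidic, non-hydrogen-bonded 4-OH (the 2-OH is tied up in a hydrogen bond to the CHO), and SN2 at the primary allylic bromide leaves the 2E alkene untouched.

**Step 2**
Reactants: 4, 4-ethynylphenol
Product: 5, tert-butyl(4-ethynylphenoxy)dimethylsilane
Conditions: TBSCl (1.1 equiv), imidazole (1.5 equiv), CH2Cl2, 0 °C → rt
Reagents that add atoms: TBSCl, CC(C)(C)[Si](C)(C)Cl
Why: Standard phenol silylation; it masks the second phenol (which would otherwise compete for Rh) and stabilises the polymerisation-prone ethynylphenol.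

**Step 3 (key step)**
Reactants: 3, 4-geranyloxy-2-hydroxybenzaldehyde; 5, tert-butyl(4-ethynylphenoxy)dimethylsilane
Product: 6, (2E)-3-{4-[(tert-butyldimethylsilyl)oxy]phenyl}-1-(4-{[(2E)-3,7-dimethylocta-2,6-dien-1-yl]oxy}-2-hydroxyphenyl)prop-2-en-1-one
Conditions: [RhCl(cod)]2 (2.5 mol %), dppf (5 mol %), Na2CO3 (10 mol %), toluene, 80–100 °C, Ar; 5 (1.3 equiv) added slowly by syringe pump
Reagents that add atoms: none (all atoms of 3 and 5 are retained)
Why: Chelation-assisted Rh-catalysed intermolecular alkyne hydroacylation of a salicylaldehyde, in which the phenoxide-bound acyl–Rh–H species resists decarbonylation, Rh adds to the less hindered terminal alkyne carbon to give the linear enone, and syn H/acyl delivery followed by C–C reductive elimination fixes the E geometry. The geranyl trisubstituted alkenes are too hindered to insert, and the temperature is well below that of an aryl geranyl ether Claisen rearrangement. The reaction class is known for terminal alkynes, but linear selectivity with an electron-rich aryl alkyne is the accepted risk.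

**Step 4**
Reactants: 6, TBS-protected chalcone
Product: 7, (2E)-1-(4-{[(2E)-3,7-dimethylocta-2,6-dien-1-yl]oxy}-2-hydroxyphenyl)-3-(4-hydroxyphenyl)prop-2-en-1-one (target, EANPDB:LEGU_00029)
Conditions: TBAF (1.1 equiv), AcOH (1.1 equiv), THF, 0 °C, 20 min; pH 7 buffer work-up
Reagents that add atoms: none
Why: Fluoride-mediated cleavage of the aryl silyl ether (Si–F bond formation, phenoxide leaving group) is fast at 0 °C, and the AcOH buffer prevents base-induced oxa-Michael closure to the flavanone or E/Z erosion, while the allylic ether and enone are inert.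

## Compound list

1 | 2,4-dihydroxybenzaldehyde | O=Cc1ccc(O)cc1O | starting material
2 | geranyl bromide, (2E)-1-bromo-3,7-dimethylocta-2,6-diene | CC(C)=CCC/C(C)=C/CBr | starting material
3 | 4-{[(2E)-3,7-dimethylocta-2,6-dien-1-yl]oxy}-2-hydroxybenzaldehyde | CC(C)=CCC/C(C)=C/COc1ccc(C=O)c(O)c1 | intermediate
4 | 4-ethynylphenol | C#Cc1ccc(O)cc1 | starting material
5 | tert-butyl(4-ethynylphenoxy)dimethylsilane | C#Cc1ccc(O[Si](C)(C)C(C)(C)C)cc1 | intermediate
6 | (2E)-3-{4-[(tert-butyldimethylsilyl)oxy]phenyl}-1-(4-{[(2E)-3,7-dimethylocta-2,6-dien-1-yl]oxy}-2-hydroxyphenyl)prop-2-en-1-one | CC(C)=CCC/C(C)=C/COc1ccc(C(=O)/C=C/c2ccc(O[Si](C)(C)C(C)(C)C)cc2)c(O)c1 | intermediate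
7 | 4'-O-geranylisoliquiritigenin, (2E)-1-(4-{[(2E)-3,7-dimethylocta-2,6-dien-1-yl]oxy}-2-hydroxyphenyl)-3-(4-hydroxyphenyl)prop-2-en-1-one | CC(C)=CCC/C(C)=C/COc1ccc(C(=O)/C=C/c2ccc(O)cc2)c(O)c1 | target

## Summary

Total step count: 4 (convergent).
Longest linear sequence: 3 steps (1 → 3 → 6 → 7, or equally 4 → 5 → 6 → 7).

Three steps most likely to fail, each with a fallback that changes the approach:

1. **Step 3, hydroacylation.** Risks are branched (1,1-disubstituted) enone, Rh-mediated alkyne dimerisation or oligomerisation, partial flavanone closure, and Rh ionisation of the allylic ether. Fallback: fix the regiochemistry by construction. Convert 3 to the aryl vinyl ketone (vinylMgBr, then MnO2) and form the Cβ–aryl bond by Mizoroki–Heck coupling with tert-butyl(4-iodophenoxy)dimethylsilane, which can only give the linear E-chalcone.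
2. **Step 1, mono-O-geranylation.** Risks are 2,4-bis-alkylation and C-geranylation of the resorcinol-type phenoxide. Fallback: Mitsunobu etherification of 1 with geraniol (PPh3, DIAD, THF, 0 °C). This activates the alcohol instead of generating a free phenoxide, selects the more acidic non-chelated 4-OH, and suppresses C-alkylation.
3. **Step 4, desilylation.** Risk is fluoride or base-triggered cyclisation of the 2'-hydroxychalcone to the flavanone, or loss of material. Fallback: change the protecting-group strategy. Carry the B-ring phenol through Step 3 as the acetate (4-ethynylphenyl acetate) and unmask with K2CO3/MeOH, where the chalcone is stable as its phenolate as under Claisen–Schmidt conditions. Alternatively, omit protection and use freshly prepared 4-ethynylphenol directly in the hydroacylation.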